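**Strategy**

The lower dihydroflavonol unit hides a salicylaldehyde: phenolic O1 and carbonyl carbon C4 sit ortho on ring A (O1–C8a=C4a–C4). The upper robinetinidol unit is therefore first attached to cyclohexane-1,3-dione, a resorcinol surrogate that can only react at the carbon between its two oxygens. This adduct is aromatised and formylated to a 3-flavanyl salicylaldehyde. Ring C of the lower unit is then closed in one operation by an amine-catalysed oxa-Michael/aldol condensation with 3,4,5-tris(benzyloxy)cinnamaldehyde: O1 adds to C2 and C3 adds to C4, with C2 set by the catalyst. The resulting 2H-chromene-3-carbaldehyde is decarbonylated, dihydroxylated and oxidised at C4; hydrogenolysis finishes the synthesis.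

Key step: step 7

Remark: the target is read as robinetinidol-(4α→8)-(2R,3R)-dihydrorobinetin, with a (2R,3S,4S) upper unit (2,3-trans-3,4-trans) and a (2R,3R) lower unit. Flavonoid locants are used for both units. U stands for the (2R,3S,4S)-7-(benzyloxy)-3-hydroxy-2-[3,4,5-tris(benzyloxy)phenyl]chroman-4-yl group. (+)-Dihydrorobinetin, cyclohexane-1,3-dione, 3,4,5-tris(benzyloxy)benzaldehyde and (triphenylphosphoranylidene)acetaldehyde are taken as commercial.

**Route**

Step 1
Reactants: 1 (+)-(2R,3R)-dihydrorobinetin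
Product: 2 (2R,3S,4R)-leucorobinetinidin (2,3-trans-3,4-trans flavan-3,4-diol)
Conditions: NaBH4, EtOH, 0 °C to rt
Reagents that add atoms: none
Why: Borohydride reduction of the aryl ketone, with axial hydride delivery expected to give the equatorial 4-hydroxyl (3,4-trans), although this centre is ionised in step 2 and need not be controlled.

Step 2
Reactants: 2 (2R,3S,4R)-leucorobinetinidin; 3 cyclohexane-1,3-dione
Product: 5 3-hydroxy-2-[(2R,3S,4S)-3,7-dihydroxy-2-(3,4,5-trihydroxyphenyl)chroman-4-yl]cyclohex-2-en-1-one, via benzylic cation 4 (not isolated)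
Conditions: 3 (10 equiv), 0.1 M HCl, H2O/dioxane, rt, N2
Reagents that add atoms: none
Why: Acid ionises the C4 hydroxyl to cation 4 (stabilised by the para 7-hydroxyl and the ring oxygen), and the enol of 3, nucleophilic only at its C2, should capture it anti to the C3 hydroxyl to give the all-equatorial 3,4-trans (4S) adduct (SN1 benzylation of a 1,3-dicarbonyl, the flavan-3,4-diol condensation of proanthocyanidin chemistry); the excess of 3 suppresses self-condensation of 2.

Step 3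
Reactants: 5 3-hydroxy-2-[(2R,3S,4S)-3,7-dihydroxy-2-(3,4,5-trihydroxyphenyl)chroman-4-yl]cyclohex-2-en-1-one
Product: 6 3-(benzyloxy)-2-U-cyclohex-2-en-1-one
Conditions: BnBr (6 equiv), K2CO3, DMF, rt, argon
Reagents that add atoms: benzyl bromide BrCc1ccccc1
Why: Williamson etherification of the four phenols and O-alkylation of the acidic enol of the hindered 2-substituted dione, while the aliphatic C3 hydroxyl is too weakly acidic for K2CO3.

Step 4
Reactants: 6 3-(benzyloxy)-2-U-cyclohex-2-en-1-one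
Product: 9 3-(benzyloxy)-2-U-phenol, via selenide 7 (not isolated), via dienone 8 (not isolated)
Conditions: LDA (2.2 equiv), THF, −78 °C; PhSeBr; then H2O2, pyridine, CH2Cl2, 0 °C to rt
Reagents that add atoms: none
Why: Kinetic α′-deprotonation of the vinylogous ester (the second equivalent of base covers the C3 hydroxyl), selenenylation to 7, then oxidation at selenium and syn-elimination to dienone 8, which tautomerises to the phenol (selenoxide elimination and aromatisation).

Step 5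
Reactants: 9 3-(benzyloxy)-2-U-phenol
Product: 11 4-(benzyloxy)-2-hydroxy-3-U-benzaldehyde, via hydroxymethylphenol 10 (not isolated)
Conditions: MgCl2, Et3N, (CH2O)n, THF, reflux
Reagents that add atoms: paraformaldehyde (as formaldehyde) C=O
Why: Casnati–Skattebøl ortho-formylation, in which the magnesium phenoxide directs formaldehyde to the only free ortho position to give 10 and a second formaldehyde oxidises it by Oppenauer-type hydride transfer.

Step 6
Reactants: 12 3,4,5-tris(benzyloxy)benzaldehyde; 13 (triphenylphosphoranylidene)acetaldehyde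
Product: 14 (E)-3-[3,4,5-tris(benzyloxy)phenyl]prop-2-enal
Conditions: toluene, 80 °C
Reagents that add atoms: none
Why: Wittig olefination with a stabilised ylide, which should give the (E)-enal.

Step 7
Reactants: 11 4-(benzyloxy)-2-hydroxy-3-U-benzaldehyde; 14 (E)-3-[3,4,5-tris(benzyloxy)phenyl]prop-2-enal
Product: 16 (2R)-7-(benzyloxy)-8-U-2-[3,4,5-tris(benzyloxy)phenyl]-2H-chromene-3-carbaldehyde, via aldol adduct 15 (not isolated)
Conditions: (S)-2-[diphenyl(trimethylsilyloxy)methyl]pyrrolidine (30 mol%), 2-nitrobenzoic acid (30 mol%), 4 Å MS, toluene, rt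
Reagents that add atoms: none
Why: The amine condenses with enal 14 to an iminium ion, phenolic O1 of 11 adds to its β-carbon (oxa-Michael, O1–C2), and the resulting enamine attacks the ortho formyl carbon (intramolecular aldol, C3–C4); dehydration of 15 and hydrolysis release 16 and the catalyst. The closest known reaction is the diarylprolinol silyl ether-catalysed oxa-Michael/aldol condensation of salicylaldehydes with cinnamaldehydes to 2-aryl-2H-chromene-3-carbaldehydes. Ring C is closed by a 6-exo-trig aldol addition of the enamine carbon onto the aldehyde. C2 is the only new stereocentre that survives: the diphenyl(silyloxy)methyl group shields one face of the (E)-iminium, so the (S)-catalyst should send O1 to the open face and give (2R), while C3 and C4 of 15 are erased by dehydration. The step needs O1 rather than the aliphatic hydroxyl of U to add, which the acidity of the phenol and the fact that only O1 has an aldehyde in reach for the irreversible ring closure should secure. It also needs catalyst control to override the neighbouring chiral flavanyl group, and any C2 epimer is a diastereomer removable by chromatography.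

Step 8
Reactants: 16 (2R)-7-(benzyloxy)-8-U-2-[3,4,5-tris(benzyloxy)phenyl]-2H-chromene-3-carbaldehyde
Product: 17 (2S)-7-(benzyloxy)-8-U-2-[3,4,5-tris(benzyloxy)phenyl]-2H-chromene
Conditions: RhCl(PPh3)3 (1.1 equiv), toluene, 90–100 °C
Reagents that add atoms: none
Why: Tsuji–Wilkinson decarbonylation (oxidative addition of the formyl C–H bond to monovalent rhodium, carbonyl de-insertion, C–H reductive elimination) replaces CHO by H without touching C2, whose descriptor changes to S only because the CIP priorities change.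

Step 9
Reactants: 17 (2S)-7-(benzyloxy)-8-U-2-[3,4,5-tris(benzyloxy)phenyl]-2H-chromene
Product: 18 (2R,3S,4S)-7-(benzyloxy)-8-U-2-[3,4,5-tris(benzyloxy)phenyl]chromane-3,4-diol
Conditions: OsO4 (5 mol%), NMO (1.5 equiv), acetone/H2O, 0 °C to rt
Reagents that add atoms: osmium tetroxide O=[Os](=O)(=O)=O; N-methylmorpholine N-oxide C[N+]1([O-])CCOCC1
Why: Upjohn syn-dihydroxylation of the electron-rich styrenic C3=C4 bond from the face anti to the C2 aryl group, which should set C3 (S) and C4 (S) as the 2,3-trans-3,4-cis diol.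

Step 10
Reactants: 18 (2R,3S,4S)-7-(benzyloxy)-8-U-2-[3,4,5-tris(benzyloxy)phenyl]chromane-3,4-diol
Product: 19 (2R,3R)-7-(benzyloxy)-3-hydroxy-8-U-2-[3,4,5-tris(benzyloxy)phenyl]chroman-4-one
Conditions: activated MnO2 (excess), CH2Cl2, rt
Reagents that add atoms: none
Why: Chemoselective benzylic oxidation, in which MnO2 should oxidise only the C4 carbinol (activated by the ortho and para oxygens of ring A) and leave the two homobenzylic C3 hydroxyls and the 2,3-trans C3 configuration (also the thermodynamically preferred one) untouched.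

Step 11
Reactants: 19 (2R,3R)-7-(benzyloxy)-3-hydroxy-8-U-2-[3,4,5-tris(benzyloxy)phenyl]chroman-4-one
Product: 20 robinetinidol-(4α→8)-(2R,3R)-dihydrorobinetin (target)
Conditions: H2 (1 atm), Pd(OH)2/C, THF/MeOH, rt
Reagents that add atoms: none
Why: Hydrogenolysis of the eight benzyl ethers under neutral conditions, which the aryl ketone, the ring C–O bonds and the interflavan bond should survive.

**Compound list**

1 | (+)-dihydrorobinetin, (2R,3R)-3,7-dihydroxy-2-(3,4,5-trihydroxyphenyl)chroman-4-one | O=C1c2ccc(O)cc2O[C@H](c2cc(O)c(O)c(O)c2)[C@H]1O | starting material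
2 | (2R,3S,4R)-leucorobinetinidin, (2R,3S,4R)-2-(3,4,5-trihydroxyphenyl)chromane-3,4,7-triol | O[C@@H]1c2ccc(O)cc2O[C@H](c2cc(O)c(O)c(O)c2)[C@H]1O | intermediate
3 | cyclohexane-1,3-dione | O=C1CCCC(=O)C1 | starting material
4 | (2R,3S)-3,7-dihydroxy-2-(3,4,5-trihydroxyphenyl)chroman-4-ylium (C4 benzylic cation) | [CH+]1c2ccc(O)cc2O[C@H](c2cc(O)c(O)c(O)c2)[C@H]1O | intermediate
5 | 3-hydroxy-2-[(2R,3S,4S)-3,7-dihydroxy-2-(3,4,5-trihydroxyphenyl)chroman-4-yl]cyclohex-2-en-1-one | O=C1CCCC(O)=C1[C@@H]3c4ccc(O)cc4O[C@H](c4cc(O)c(O)c(O)c4)[C@H]3O | intermediate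
6 | 3-(benzyloxy)-2-U-cyclohex-2-en-1-one | O=C1CCCC(OCc2ccccc2)=C1[C@@H]3c4ccc(OCc5ccccc5)cc4O[C@H](c4cc(OCc5ccccc5)c(OCc5ccccc5)c(OCc5ccccc5)c4)[C@H]3O | intermediate
7 | 3-(benzyloxy)-6-(phenylselanyl)-2-U-cyclohex-2-en-1-one (both C6 epimers) | O=C1C([Se]c2ccccc2)CCC(OCc2ccccc2)=C1[C@@H]3c4ccc(OCc5ccccc5)cc4O[C@H](c4cc(OCc5ccccc5)c(OCc5ccccc5)c(OCc5ccccc5)c4)[C@H]3O | intermediate
8 | 3-(benzyloxy)-2-U-cyclohexa-2,5-dien-1-one | O=C1C=CCC(OCc2ccccc2)=C1[C@@H]3c4ccc(OCc5ccccc5)cc4O[C@H](c4cc(OCc5ccccc5)c(OCc5ccccc5)c(OCc5ccccc5)c4)[C@H]3O | intermediate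
9 | 3-(benzyloxy)-2-U-phenol | Oc1cccc(OCc2ccccc2)c1[C@@H]3c4ccc(OCc5ccccc5)cc4O[C@H](c4cc(OCc5ccccc5)c(OCc5ccccc5)c(OCc5ccccc5)c4)[C@H]3O | intermediate
10 | 3-(benzyloxy)-6-(hydroxymethyl)-2-U-phenol (magnesium salt in the flask) | OCc1ccc(OCc2ccccc2)c([C@@H]3c4ccc(OCc5ccccc5)cc4O[C@H](c4cc(OCc5ccccc5)c(OCc5ccccc5)c(OCc5ccccc5)c4)[C@H]3O)c1O | intermediate
11 | 4-(benzyloxy)-2-hydroxy-3-U-benzaldehyde | O=Cc1ccc(OCc2ccccc2)c([C@@H]3c4ccc(OCc5ccccc5)cc4O[C@H](c4cc(OCc5ccccc5)c(OCc5ccccc5)c(OCc5ccccc5)c4)[C@H]3O)c1O | intermediate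
12 | 3,4,5-tris(benzyloxy)benzaldehyde | O=Cc1cc(OCc2ccccc2)c(OCc2ccccc2)c(OCc2ccccc2)c1 | starting material
13 | (triphenylphosphoranylidene)acetaldehyde | O=CC=P(c1ccccc1)(c1ccccc1)c1ccccc1 | starting material
14 | (E)-3-[3,4,5-tris(benzyloxy)phenyl]prop-2-enal | O=C/C=C/c1cc(OCc2ccccc2)c(OCc2ccccc2)c(OCc2ccccc2)c1 | intermediate
15 | (2S)-7-(benzyloxy)-4-hydroxy-8-U-2-[3,4,5-tris(benzyloxy)phenyl]chromane-3-carbaldehyde (C3/C4 diastereomers; same spatial arrangement at C2 as in 16) | O=CC1C(O)c2ccc(OCc6ccccc6)c([C@@H]3c4ccc(OCc5ccccc5)cc4O[C@H](c4cc(OCc5ccccc5)c(OCc5ccccc5)c(OCc5ccccc5)c4)[C@H]3O)c2O[C@@H]1c7cc(OCc6ccccc6)c(OCc6ccccc6)c(OCc6ccccc6)c7 | intermediate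
16 | (2R)-7-(benzyloxy)-8-U-2-[3,4,5-tris(benzyloxy)phenyl]-2H-chromene-3-carbaldehyde | O=CC1=Cc2ccc(OCc6ccccc6)c([C@@H]3c4ccc(OCc5ccccc5)cc4O[C@H](c4cc(OCc5ccccc5)c(OCc5ccccc5)c(OCc5ccccc5)c4)[C@H]3O)c2O[C@@H]1c7cc(OCc6ccccc6)c(OCc6ccccc6)c(OCc6ccccc6)c7 | intermediate
17 | (2S)-7-(benzyloxy)-8-U-2-[3,4,5-tris(benzyloxy)phenyl]-2H-chromene | C1=Cc2ccc(OCc6ccccc6)c([C@@H]3c4ccc(OCc5ccccc5)cc4O[C@H](c4cc(OCc5ccccc5)c(OCc5ccccc5)c(OCc5ccccc5)c4)[C@H]3O)c2O[C@@H]1c7cc(OCc6ccccc6)c(OCc6ccccc6)c(OCc6ccccc6)c7 | intermediate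
18 | (2R,3S,4S)-7-(benzyloxy)-8-U-2-[3,4,5-tris(benzyloxy)phenyl]chromane-3,4-diol (2,3-trans-3,4-cis) | O[C@H]1c2ccc(OCc6ccccc6)c([C@@H]3c4ccc(OCc5ccccc5)cc4O[C@H](c4cc(OCc5ccccc5)c(OCc5ccccc5)c(OCc5ccccc5)c4)[C@H]3O)c2O[C@H](c7cc(OCc6ccccc6)c(OCc6ccccc6)c(OCc6ccccc6)c7)[C@H]1O | intermediate
19 | (2R,3R)-7-(benzyloxy)-3-hydroxy-8-U-2-[3,4,5-tris(benzyloxy)phenyl]chroman-4-one | O=C1c2ccc(OCc6ccccc6)c([C@@H]3c4ccc(OCc5ccccc5)cc4O[C@H](c4cc(OCc5ccccc5)c(OCc5ccccc5)c(OCc5ccccc5)c4)[C@H]3O)c2O[C@H](c7cc(OCc6ccccc6)c(OCc6ccccc6)c(OCc6ccccc6)c7)[C@H]1O | intermediate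
20 | (2R,3R)-3,7-dihydroxy-8-[(2R,3S,4S)-3,7-dihydroxy-2-(3,4,5-trihydroxyphenyl)chroman-4-yl]-2-(3,4,5-trihydroxyphenyl)chroman-4-one | O=C1c2ccc(O)c([C@@H]3c4ccc(O)cc4O[C@H](c4cc(O)c(O)c(O)c4)[C@H]3O)c2O[C@H](c2cc(O)c(O)c(O)c2)[C@H]1O | target

**Step count and risks**

Total step count: 11. Longest linear sequence: 10 steps (steps 1 to 5, then 7 to 11); step 6 is a one-step side branch.

Steps most likely to fail:

1. Step 7. The phenol is flanked by the formyl group and the bulky chiral flavanyl group, so the oxa-Michael addition may be slow or reversible without ring closure. Double stereodifferentiation may also be mismatched and erode the facial selectivity at C2. The fallback sets out from 11 and uses 12. Aldehyde 12 would be converted by Takai boryl-olefination (Cl2CHB(pin), CrCl2, LiI, THF) into 2-{(E)-2-[3,4,5-tris(benzyloxy)phenyl]ethenyl}-4,4,5,5-tetramethyl-1,3,2-dioxaborolane F1, and with KHF2 into potassium (E)-trifluoro{2-[3,4,5-tris(benzyloxy)phenyl]ethenyl}borate F2. Heating 11 with F2 and dibenzylamine (Petasis-type amine-mediated 2H-chromene synthesis from a salicylaldehyde and an alkenylboron reagent) would form the same two bonds without the formyl group. It would give flavene 17 together with its (2R)-epimer F3, a diastereomer to be removed by chromatography. The route is rejoined at 17 and step 8 is then not needed.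

2. Step 8. At the temperature needed for decarbonylation, reversible 6π ring opening of the 2H-chromene may epimerise C2, and the enal may lose CO only sluggishly. The fallback sets out from 16 and avoids heat. Upjohn dihydroxylation (OsO4, NMO) anti to the C2 aryl group would give the 3-formyl-3,4-cis-diol F4. MnO2 would oxidise its benzylic C4 hydroxyl to the α-hydroxy-β-keto aldehyde F5. K2CO3 in MeOH at 0 °C would remove the formyl group by retro-Claisen cleavage, and protonation of the enediolate should give the thermodynamically favoured 2,3-trans ketone. The route is rejoined at 19, so steps 9 and 10 are skipped.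

3. Step 10. MnO2 may cleave the cis-glycol oxidatively or oxidise incompletely. The fallback sets out from 17 and never passes through the diol. Epoxidation with dimethyldioxirane (acetone, −20 °C) anti to the C2 aryl group would give the 3,4-epoxide F6. DMSO would open it at the benzylic C4 to the alkoxysulfonium betaine F7, and Et3N would then release dimethyl sulfide (Kornblum-type oxidation). The C3–O bond is never broken, and the route is rejoined at 19.

**Further compounds**

F1 | step 7 | 2-{(E)-2-[3,4,5-tris(benzyloxy)phenyl]ethenyl}-4,4,5,5-tetramethyl-1,3,2-dioxaborolane | CC1(C)OB(/C=C/c2cc(OCc3ccccc3)c(OCc3ccccc3)c(OCc3ccccc3)c2)OC1(C)C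
F2 | step 7 | potassium (E)-trifluoro{2-[3,4,5-tris(benzyloxy)phenyl]ethenyl}borate | [K+].F[B-](F)(F)/C=C/c1cc(OCc2ccccc2)c(OCc2ccccc2)c(OCc2ccccc2)c1
F3 | step 7 | (2R)-7-(benzyloxy)-8-U-2-[3,4,5-tris(benzyloxy)phenyl]-2H-chromene (C2 epimer of 17) | C1=Cc2ccc(OCc6ccccc6)c([C@@H]3c4ccc(OCc5ccccc5)cc4O[C@H](c4cc(OCc5ccccc5)c(OCc5ccccc5)c(OCc5ccccc5)c4)[C@H]3O)c2O[C@H]1c7cc(OCc6ccccc6)c(OCc6ccccc6)c(OCc6ccccc6)c7
F4 | step 8 | 7-(benzyloxy)-3,4-dihydroxy-8-U-2-[3,4,5-tris(benzyloxy)phenyl]chromane-3-carbaldehyde (both hydroxyls anti to the C2 aryl group) | O[C@H]1c2ccc(OCc6ccccc6)c([C@@H]3c4ccc(OCc5ccccc5)cc4O[C@H](c4cc(OCc5ccccc5)c(OCc5ccccc5)c(OCc5ccccc5)c4)[C@H]3O)c2O[C@H](c7cc(OCc6ccccc6)c(OCc6ccccc6)c(OCc6ccccc6)c7)[C@]1(O)C=O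
F5 | step 8 | 7-(benzyloxy)-3-hydroxy-4-oxo-8-U-2-[3,4,5-tris(benzyloxy)phenyl]chromane-3-carbaldehyde (3-hydroxyl anti to the C2 aryl group) | O=C1c2ccc(OCc6ccccc6)c([C@@H]3c4ccc(OCc5ccccc5)cc4O[C@H](c4cc(OCc5ccccc5)c(OCc5ccccc5)c(OCc5ccccc5)c4)[C@H]3O)c2O[C@H](c7cc(OCc6ccccc6)c(OCc6ccccc6)c(OCc6ccccc6)c7)[C@]1(O)C=O
F6 | step 10 | 7-(benzyloxy)-3,4-epoxy-8-U-2-[3,4,5-tris(benzyloxy)phenyl]chromane (epoxide anti to the C2 aryl group) | O1[C@H]2c8ccc(OCc6ccccc6)c([C@@H]3c4ccc(OCc5ccccc5)cc4O[C@H](c4cc(OCc5ccccc5)c(OCc5ccccc5)c(OCc5ccccc5)c4)[C@H]3O)c8O[C@H](c7cc(OCc6ccccc6)c(OCc6ccccc6)c(OCc6ccccc6)c7)[C@H]21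
F7 | step 10 | dimethyl{[7-(benzyloxy)-3-oxido-8-U-2-[3,4,5-tris(benzyloxy)phenyl]chroman-4-yl]oxy}sulfonium betaine (C4 epimers; C3 oxygen anti to the C2 aryl group) | C[S+](C)OC1c8ccc(OCc6ccccc6)c([C@@H]3c4ccc(OCc5ccccc5)cc4O[C@H](c4cc(OCc5ccccc5)c(OCc5ccccc5)c(OCc5ccccc5)c4)[C@H]3O)c8O[C@H](c7cc(OCc6ccccc6)c(OCc6ccccc6)c(OCc6ccccc6)c7)[C@H]1[O-]
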